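**Retrosynthetic overview**

1. Enabling feature: the oxane oxygen lies between two fully substituted carbons, C(CH3)2 and C(CH3)(CHBr–R). The O–C(CH3)2 unit is read as a lactone O–C(=O), that is as CO2, and the neighbouring CHBr / C–O pair as the anti adduct of an (E)-trisubstituted alkene.
2. Key disconnection: the ring O–C(CH3)(CHBr–R) bond and the ring CH–C(CH3)2 bond are cut together. This gives an open-chain primary alkyl bromide plus CO2, joined by carboxylation and bromolactonization in one flask.
3. The lactone carbonyl (the temporary oxidation level) is then turned into the gem-dimethyl carbon through the ring enol ether: first methyl by enol phosphate coupling, ring bromine by bromo-methoxylation, second methyl with AlMe3.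
4. The open-chain bromide comes from (S)-linalool (carbinol stereocentre), isopropenylmagnesium bromide and triethyl orthoacetate; a Johnson–Claisen rearrangement sets the (E)-alkene.
5. Ring order: one ring only, the oxane, closed in the key step as a δ-lactone.

Key step: step 7

Remark: (S)-(+)-linalool of high enantiomeric purity is taken as a commercial chiral-pool material, and the pseudoenantiomer of the cinchona catalyst in step 7 is the one whose sense of induction gives the (1R,6S) lactone, to be assigned on a model acid.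

**Route**

Step 1
Reactants: 1 (S)-linalool
Product: 2 tert-butyl{[(3S)-3,7-dimethylocta-1,6-dien-3-yl]oxy}dimethylsilane
Conditions: TBSOTf, 2,6-lutidine, CH2Cl2, 0 °C → rt
Reagents that add atoms: tert-butyldimethylsilyl trifluoromethanesulfonate, CC(C)(C)[Si](C)(C)OS(=O)(=O)C(F)(F)F
Why: Silyl triflate/lutidine silylation of the hindered tertiary allylic alcohol; the bulky tert-butyldimethylsilyl (TBS) ether later keeps this oxygen out of the bromonium chemistry, and the carbinol stereocentre is taken unchanged from the chiral pool.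

Step 2
Reactants: 2 tert-butyl{[(3S)-3,7-dimethylocta-1,6-dien-3-yl]oxy}dimethylsilane
Product: 3 (4S)-4-[(tert-butyldimethylsilyl)oxy]-4-methylhex-5-enal
Conditions: O3, CH2Cl2/MeOH, NaHCO3, −78 °C, to Sudan red end point; then Me2S, −78 °C → rt
Reagents that add atoms: ozone, [O-][O+]=O
Why: Chemoselective ozonolysis, since the electron-rich trisubstituted alkene should react far faster than the monosubstituted vinyl group next to the silyloxy-bearing quaternary carbon.

Step 3
Reactants: 3 (4S)-4-[(tert-butyldimethylsilyl)oxy]-4-methylhex-5-enal; 4 isopropenylmagnesium bromide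
Product: 5 (3RS,6S)-6-[(tert-butyldimethylsilyl)oxy]-2,6-dimethylocta-1,7-dien-3-ol (both carbinol epimers)
Conditions: THF, −78 → 0 °C; aq NH4Cl
Reagents that add atoms: none
Why: Grignard addition to the aldehyde; the new carbinol centre is left as a mixture because it is destroyed in the next step.

Step 4
Reactants: 5 (3RS,6S)-6-[(tert-butyldimethylsilyl)oxy]-2,6-dimethylocta-1,7-dien-3-ol; 6 triethyl orthoacetate
Product: 8 ethyl (4E,8S)-8-[(tert-butyldimethylsilyl)oxy]-4,8-dimethyldeca-4,9-dienoate, via ketene acetal 7 (not isolated)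
Conditions: EtCO2H (cat.), neat 6, 140 °C, EtOH distilled off
Reagents that add atoms: none
Why: Johnson–Claisen rearrangement through a chair transition state with the carbinol substituent equatorial, which should give the (E)-trisubstituted alkene from either carbinol epimer (stereoconvergent) and adds two chain carbons.

Step 5
Reactants: 8 ethyl (4E,8S)-8-[(tert-butyldimethylsilyl)oxy]-4,8-dimethyldeca-4,9-dienoate
Product: 9 (4E,8S)-8-[(tert-butyldimethylsilyl)oxy]-4,8-dimethyldeca-4,9-dien-1-ol
Conditions: LiAlH4, Et2O, 0 °C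
Reagents that add atoms: none
Why: Hydride reduction of the ester to the primary alcohol; alkenes and the silyl ether are inert.

Step 6
Reactants: 9 (4E,8S)-8-[(tert-butyldimethylsilyl)oxy]-4,8-dimethyldeca-4,9-dien-1-ol
Product: 10 tert-butyl{[(3S,6E)-10-bromo-3,7-dimethyldeca-1,6-dien-3-yl]oxy}dimethylsilane
Conditions: CBr4, PPh3, 2,6-lutidine, CH2Cl2, 0 °C
Reagents that add atoms: carbon tetrabromide, BrC(Br)(Br)Br
Why: Appel bromination of the primary alcohol under buffered, neutral conditions that should spare the tertiary allylic silyl ether.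

Step 7
Reactants: 10 tert-butyl{[(3S,6E)-10-bromo-3,7-dimethyldeca-1,6-dien-3-yl]oxy}dimethylsilane; 11 carbon dioxide
Product: 14 (6S)-6-[(1R,4S)-1-bromo-4-[(tert-butyldimethylsilyl)oxy]-4-methylhex-5-en-1-yl]-6-methyloxan-2-one, via alkylmagnesium bromide 12 (not isolated), via dienoic acid 13 (not isolated)
Conditions: Mg, THF, 40 °C; CO2, −20 °C → rt; HCl (1 equiv, Et2O), −78 °C, then solvent exchange to CHCl3/toluene; cinchona alkaloid 9-O-(N-arylthiocarbamate) catalyst (10 mol%), NBS, −60 °C
Reagents that add atoms: N-bromosuccinimide, O=C1CCC(=O)N1Br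
Why: Proposed new method: the alkylmagnesium bromide 12 (polarity reversal of the C–Br carbon) attacks CO2 and forges the C–C bond, and the liberated acid 13 then undergoes bromolactonization in which Br+ from NBS adds to the (E)-trisubstituted alkene and the carboxylate oxygen opens the bromiranium ion at the methyl-bearing carbon, forging the C–O bond; the closest known reaction types are Grignard carboxylation and the cinchona-thiocarbamate- or trisimidazoline-catalysed enantioselective bromolactonization of 5-substituted hex-5-enoic acids, which have not been shown for an all-aliphatic trisubstituted alkene or in one flask with the carboxylation. The ring closes in the 6-exo-trig mode at the more substituted (Markovnikov) alkene carbon. Anti opening of the bromiranium ion on the (E)-alkene fixes the relative configuration of the CHBr carbon and the quaternary C–O carbon, and the chiral catalyst, ion-paired with the carboxylate, should choose the alkene face and so the absolute configuration (1R in the side chain, 6S in the ring), the silyloxy stereocentre being too remote to interfere. Chemoselectivity for the trisubstituted alkene over the vinyl group should follow from its much higher nucleophilicity, and the bulky silyl ether should keep its oxygen from competing with the carboxylate.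

Step 8
Reactants: 14 (6S)-6-[(1R,4S)-1-bromo-4-[(tert-butyldimethylsilyl)oxy]-4-methylhex-5-en-1-yl]-6-methyloxan-2-one
Product: 15 (2S)-2-[(1R,4S)-1-bromo-4-[(tert-butyldimethylsilyl)oxy]-4-methylhex-5-en-1-yl]-2-methyl-3,4-dihydro-2H-pyran-6-yl diphenyl phosphate
Conditions: (PhO)2P(O)Cl, then KN(SiMe3)2, THF/HMPA, −78 °C
Reagents that add atoms: diphenyl chlorophosphate, O=P(Cl)(Oc1ccccc1)Oc1ccccc1
Why: Enol phosphate formation with in situ trapping of the potassium lactone enolate, which at −78 °C should outrun any reaction at the hindered secondary bromide.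

Step 9
Reactants: 15 (2S)-2-[(1R,4S)-1-bromo-4-[(tert-butyldimethylsilyl)oxy]-4-methylhex-5-en-1-yl]-2-methyl-3,4-dihydro-2H-pyran-6-yl diphenyl phosphate
Product: 16 (2S)-2-[(1R,4S)-1-bromo-4-[(tert-butyldimethylsilyl)oxy]-4-methylhex-5-en-1-yl]-2,6-dimethyl-3,4-dihydro-2H-pyran
Conditions: AlMe3, Pd(PPh3)4 (5 mol%), ClCH2CH2Cl, rt
Reagents that add atoms: trimethylaluminium, C[Al](C)C
Why: Palladium-catalysed cross-coupling of the ketene acetal phosphate with AlMe3 (zerovalent palladium inserts into the C–O bond, methyl transfer, reductive elimination) installs the first methyl group and places the enol ether double bond regiospecifically in the ring.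

Step 10
Reactants: 16 (2S)-2-[(1R,4S)-1-bromo-4-[(tert-butyldimethylsilyl)oxy]-4-methylhex-5-en-1-yl]-2,6-dimethyl-3,4-dihydro-2H-pyran
Product: 17 (2S,3S,6S)-3-bromo-6-[(1R,4S)-1-bromo-4-[(tert-butyldimethylsilyl)oxy]-4-methylhex-5-en-1-yl]-2-methoxy-2,6-dimethyloxane
Conditions: NBS, MeOH/CH2Cl2, NaHCO3, −78 °C
Reagents that add atoms: N-bromosuccinimide, O=C1CCC(=O)N1Br; methanol, CO
Why: Bromoalkoxylation of the cyclic enol ether, in which Br+ should add to the β-carbon along the axial trajectory of the half-chair that holds the bulky bromoalkyl chain pseudo-equatorial, placing the new bromine cis to that chain (3S), while methanol captures the oxocarbenium ion trans to bromine.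

Step 11
Reactants: 17 (2S,3S,6S)-3-bromo-6-[(1R,4S)-1-bromo-4-[(tert-butyldimethylsilyl)oxy]-4-methylhex-5-en-1-yl]-2-methoxy-2,6-dimethyloxane
Product: 18 (3S,6S)-3-bromo-6-[(1R,4S)-1-bromo-4-[(tert-butyldimethylsilyl)oxy]-4-methylhex-5-en-1-yl]-2,2,6-trimethyloxane
Conditions: AlMe3 (4 equiv), CH2Cl2, −78 → 0 °C
Reagents that add atoms: trimethylaluminium, C[Al](C)C
Why: Lewis-acid-mediated C-methylation of a cyclic ketal, in which AlMe3 should ionise the exocyclic C–OMe bond (the ring oxygen is shielded by two fully substituted carbons) and transfer methyl to the bromine-bridged oxocarbenium ion; the carbon becomes the gem-dimethyl carbon, so no stereocentre arises and the former lactone oxidation level is erased.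

Step 12
Reactants: 18 (3S,6S)-3-bromo-6-[(1R,4S)-1-bromo-4-[(tert-butyldimethylsilyl)oxy]-4-methylhex-5-en-1-yl]-2,2,6-trimethyloxane
Product: 19 (3S,6R)-6-bromo-6-[(2S,5S)-5-bromo-2,6,6-trimethyloxan-2-yl]-3-methylhex-1-en-3-ol
Conditions: HF·pyridine, pyridine, THF, 0 °C → rt
Reagents that add atoms: none
Why: Fluoride cleavage of the tertiary silyl ether under buffered conditions that should spare both secondary bromides and the tertiary allylic alcohol.

**Compound list**

1 | (S)-linalool | C=C[C@@](C)(O)CCC=C(C)C | starting material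
2 | tert-butyl{[(3S)-3,7-dimethylocta-1,6-dien-3-yl]oxy}dimethylsilane | C=C[C@@](C)(O[Si](C)(C)C(C)(C)C)CCC=C(C)C | intermediate
3 | (4S)-4-[(tert-butyldimethylsilyl)oxy]-4-methylhex-5-enal | C=C[C@@](C)(O[Si](C)(C)C(C)(C)C)CCC=O | intermediate
4 | isopropenylmagnesium bromide | CC(=C)[Mg]Br | starting material
5 | (3RS,6S)-6-[(tert-butyldimethylsilyl)oxy]-2,6-dimethylocta-1,7-dien-3-ol | C=C[C@@](C)(O[Si](C)(C)C(C)(C)C)CCC(O)C(C)=C | intermediate
6 | triethyl orthoacetate | CCOC(C)(OCC)OCC | starting material
7 | mixed ketene acetal of 5 (1-ethoxyvinyl ether) | C=C[C@@](C)(O[Si](C)(C)C(C)(C)C)CCC(OC(=C)OCC)C(C)=C | intermediate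
8 | ethyl (4E,8S)-8-[(tert-butyldimethylsilyl)oxy]-4,8-dimethyldeca-4,9-dienoate | C=C[C@@](C)(O[Si](C)(C)C(C)(C)C)CC/C=C(\C)CCC(=O)OCC | intermediate
9 | (4E,8S)-8-[(tert-butyldimethylsilyl)oxy]-4,8-dimethyldeca-4,9-dien-1-ol | C=C[C@@](C)(O[Si](C)(C)C(C)(C)C)CC/C=C(\C)CCCO | intermediate
10 | tert-butyl{[(3S,6E)-10-bromo-3,7-dimethyldeca-1,6-dien-3-yl]oxy}dimethylsilane | C=C[C@@](C)(O[Si](C)(C)C(C)(C)C)CC/C=C(\C)CCCBr | intermediate
11 | carbon dioxide | O=C=O | starting material
12 | {(4E,8S)-8-[(tert-butyldimethylsilyl)oxy]-4,8-dimethyldeca-4,9-dien-1-yl}magnesium bromide | C=C[C@@](C)(O[Si](C)(C)C(C)(C)C)CC/C=C(\C)CCC[Mg]Br | intermediate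
13 | (5E,9S)-9-[(tert-butyldimethylsilyl)oxy]-5,9-dimethylundeca-5,10-dienoic acid | C=C[C@@](C)(O[Si](C)(C)C(C)(C)C)CC/C=C(\C)CCCC(=O)O | intermediate
14 | (6S)-6-[(1R,4S)-1-bromo-4-[(tert-butyldimethylsilyl)oxy]-4-methylhex-5-en-1-yl]-6-methyloxan-2-one | C=C[C@@](C)(O[Si](C)(C)C(C)(C)C)CC[C@@H](Br)[C@]1(C)CCCC(=O)O1 | intermediate
15 | (2S)-2-[(1R,4S)-1-bromo-4-[(tert-butyldimethylsilyl)oxy]-4-methylhex-5-en-1-yl]-2-methyl-3,4-dihydro-2H-pyran-6-yl diphenyl phosphate | C=C[C@@](C)(O[Si](C)(C)C(C)(C)C)CC[C@@H](Br)[C@]1(C)CCC=C(OP(=O)(Oc2ccccc2)Oc2ccccc2)O1 | intermediate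
16 | (2S)-2-[(1R,4S)-1-bromo-4-[(tert-butyldimethylsilyl)oxy]-4-methylhex-5-en-1-yl]-2,6-dimethyl-3,4-dihydro-2H-pyran | C=C[C@@](C)(O[Si](C)(C)C(C)(C)C)CC[C@@H](Br)[C@]1(C)CCC=C(C)O1 | intermediate
17 | (2S,3S,6S)-3-bromo-6-[(1R,4S)-1-bromo-4-[(tert-butyldimethylsilyl)oxy]-4-methylhex-5-en-1-yl]-2-methoxy-2,6-dimethyloxane | C=C[C@@](C)(O[Si](C)(C)C(C)(C)C)CC[C@@H](Br)[C@]1(C)CC[C@H](Br)[C@@](C)(OC)O1 | intermediate
18 | (3S,6S)-3-bromo-6-[(1R,4S)-1-bromo-4-[(tert-butyldimethylsilyl)oxy]-4-methylhex-5-en-1-yl]-2,2,6-trimethyloxane | C=C[C@@](C)(O[Si](C)(C)C(C)(C)C)CC[C@@H](Br)[C@]1(C)CC[C@H](Br)C(C)(C)O1 | intermediate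
19 | (3S,6R)-6-bromo-6-[(2S,5S)-5-bromo-2,6,6-trimethyloxan-2-yl]-3-methylhex-1-en-3-ol | C=C[C@@](C)(O)CC[C@@H](Br)[C@]1(C)CC[C@H](Br)C(C)(C)O1 | target

**Step count and risks**

Total step count: 12. Longest linear sequence: 12 steps (from 1).

Steps most likely to fail:

1. Step 7 (Proposed new method). The catalyst may fail to control the face of bromiranium formation on the all-aliphatic alkene, or may be inhibited by magnesium salts carried over from the carboxylation, so that both anti adducts form. The fallback uses known chemistry and sets out from 10. The carboxylation would be run on its own and the acid 13 isolated, then O-methylated (MeI, K2CO3, DMF) to methyl (5E,9S)-9-[(tert-butyldimethylsilyl)oxy]-5,9-dimethylundeca-5,10-dienoate F1. Shi epoxidation (KHSO5, K2CO3 buffer, MeCN/dimethoxymethane, 0 °C) with the ketone enantiomer that delivers the (S,S)-epoxide (expected to be the L-fructose-derived one, by analogy with the (R,R) sense of the D-fructose-derived ketone on (E)-trisubstituted alkenes) would give methyl 4-{(2S,3S)-3-[(3S)-3-[(tert-butyldimethylsilyl)oxy]-3-methylpent-4-en-1-yl]-2-methyloxiran-2-yl}butanoate F2. Opening with Li2NiBr4 (THF, 0 °C) at the less substituted epoxide carbon with inversion would give the bromohydrin ester methyl (5S,6R,9S)-6-bromo-9-[(tert-butyldimethylsilyl)oxy]-5-hydroxy-5,9-dimethylundec-10-enoate F3. Lactonisation (camphorsulfonic acid cat., toluene, 50 °C) comes back to the route at 14, with both stereocentres set stereospecifically by the epoxidation.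

2. Step 11. After ionisation of the bromo ketal, the ring C–O bond may cleave instead of the C–OMe bond, or the bromine-substituted oxocarbenium ion may lose a proton before methyl transfer. The fallback sets out from 16: bromine (1 equiv, CH2Cl2, −78 °C) would add trans-diaxially to give (2R,3S,6S)-2,3-dibromo-6-[(1R,4S)-1-bromo-4-[(tert-butyldimethylsilyl)oxy]-4-methylhex-5-en-1-yl]-2,6-dimethyloxane F4. Its tertiary α-bromo ether would then be substituted with ZnMe2 (−78 → 0 °C) through the bromine-bridged cation, coming back to the route at 18 without passing through 17.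

3. Step 8. Base-induced elimination at the secondary bromide, or intramolecular C-alkylation of the lactone enolate by that bromide, may compete with O-phosphorylation. The fallback sets out from 14: addition of MeLi (1 equiv, THF, −78 °C, cold quench) would give the lactol (6S)-6-[(1R,4S)-1-bromo-4-[(tert-butyldimethylsilyl)oxy]-4-methylhex-5-en-1-yl]-2,6-dimethyloxan-2-ol F5 (anomer mixture). Dehydration with trifluoroacetic anhydride/2,6-lutidine comes back to the route at 16, so that neither the enolate nor 15 is needed.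

Further compounds
F1 | step 7 | methyl (5E,9S)-9-[(tert-butyldimethylsilyl)oxy]-5,9-dimethylundeca-5,10-dienoate | C=C[C@@](C)(O[Si](C)(C)C(C)(C)C)CC/C=C(\C)CCCC(=O)OC
F2 | step 7 | methyl 4-{(2S,3S)-3-[(3S)-3-[(tert-butyldimethylsilyl)oxy]-3-methylpent-4-en-1-yl]-2-methyloxiran-2-yl}butanoate | C=C[C@@](C)(O[Si](C)(C)C(C)(C)C)CC[C@@H]1O[C@@]1(C)CCCC(=O)OC
F3 | step 7 | methyl (5S,6R,9S)-6-bromo-9-[(tert-butyldimethylsilyl)oxy]-5-hydroxy-5,9-dimethylundec-10-enoate | C=C[C@@](C)(O[Si](C)(C)C(C)(C)C)CC[C@@H](Br)[C@@](C)(O)CCCC(=O)OC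
F4 | step 11 | (2R,3S,6S)-2,3-dibromo-6-[(1R,4S)-1-bromo-4-[(tert-butyldimethylsilyl)oxy]-4-methylhex-5-en-1-yl]-2,6-dimethyloxane | C=C[C@@](C)(O[Si](C)(C)C(C)(C)C)CC[C@@H](Br)[C@]1(C)CC[C@H](Br)[C@@](C)(Br)O1
F5 | step 8 | (6S)-6-[(1R,4S)-1-bromo-4-[(tert-butyldimethylsilyl)oxy]-4-methylhex-5-en-1-yl]-2,6-dimethyloxan-2-ol | C=C[C@@](C)(O[Si](C)(C)C(C)(C)C)CC[C@@H](Br)[C@]1(C)CCCC(C)(O)O1
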